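The 2H-pyran ring (ring B: O1, C2, C3, C4, C4a, C8a) is opened at its C3=C4 double bond. The feature exploited is that the quaternary carbon C2 is flanked by two unsaturated two-carbon units, C3(=C4) inside ring B and C1′–C2′ at the start of the side chain. In the precursor both are plain vinyl groups, so C2 is prochiral and the precursor is achiral: an aryl ether of 3-methylpenta-1,4-dien-3-ol carrying an ortho vinyl group (future C4), bromine at C5 and a SEM-protected oxygen at C8. One enantioselective ring-closing metathesis forms C3=C4, closes ring B and makes C2 stereogenic. The surviving vinyl group and the bromide then take the two side chains.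

Key step: step 6

The enantiomer of the Biphen molybdenum complex that delivers the (2R)-chromene is used in step 6.

Remark on the chemistry: the target is (R) at C2 and (E) in the side chain. Compounds 7–23 contain acid-labile allylic or bis-allylic ether and alcohol units, and from 11 on a light-sensitive 2H-chromene. Work-ups are therefore kept neutral to basic, silica is deactivated with Et3N, compounds 9–11 are kept at or below room temperature, and flasks are shielded from light.

Abbreviations: SEM = 2-(trimethylsilyl)ethoxymethyl (CH2OCH2CH2SiMe3); Biphen = 3,3′-di-tert-butyl-5,5′,6,6′-tetramethylbiphenyl-2,2′-diolate; 9-BBN = 9-borabicyclo[3.3.1]nonane; DMP = Dess–Martin periodinane; H2IMes = 1,3-dimesitylimidazolidin-2-ylidene; dppf = 1,1′-bis(diphenylphosphino)ferrocene.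

**Step 1**
Reactants: 1 6-bromo-2-fluoro-3-methoxybenzaldehyde
Product: 2 6-bromo-2-fluoro-3-hydroxybenzaldehyde
Conditions: BBr3, CH2Cl2, –78 → 0 °C; then H2O
Reagents that add atoms: none
Why: Lewis-acid aryl methyl ether cleavage (BBr3 demethylation), in which boron binds the methoxy oxygen and bromide removes the methyl group by SN2 while the aryl fluoride, aryl bromide and aldehyde are inert at low temperature.

**Step 2**
Reactants: 2 6-bromo-2-fluoro-3-hydroxybenzaldehyde
Product: 3 6-bromo-2-fluoro-3-(SEM-oxy)benzaldehyde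
Conditions: SEMCl, i-Pr2NEt, CH2Cl2, 0 °C → rt
Reagents that add atoms: 2-(trimethylsilyl)ethoxymethyl chloride (SEMCl), C[Si](C)(C)CCOCCl
Why: Williamson-type O-alkylation of the acidic phenol by the reactive chloromethyl ether (SEM protection) gives an acetal that should survive alkoxide, ylide, alkylidene, borane, Grignard and palladium chemistry and is removable by fluoride.

**Step 3**
Reactants: 4 ethyl acetate; 5 vinylmagnesium bromide
Product: 7 3-methylpenta-1,4-dien-3-ol, via but-3-en-2-one 6 (not isolated)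
Conditions: 5 (2.2 equiv), THF, 0 °C → rt; sat. aq NH4Cl; distillation
Reagents that add atoms: none
Why: Double Grignard addition to an ester, in which the first vinyl addition releases the more electrophilic but-3-en-2-one and the second adds 1,2 to it, giving the tertiary divinyl carbinol.

**Step 4**
Reactants: 7 3-methylpenta-1,4-dien-3-ol; 3 6-bromo-2-fluoro-3-(SEM-oxy)benzaldehyde
Product: 9 6-bromo-2-[(3-methylpenta-1,4-dien-3-yl)oxy]-3-(SEM-oxy)benzaldehyde, via potassium 3-methylpenta-1,4-dien-3-olate 8 (not isolated)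
Conditions: KH, THF, 0 °C; then 3, THF/DMF, –20 °C → rt
Reagents that add atoms: none
Why: Nucleophilic aromatic substitution by addition–elimination, in which the C–F carbon is activated by the ortho formyl group, fluoride is the best leaving group for the rate-determining addition so that the C–Br bond should stay intact, and the non-enolisable aldehyde only adds alkoxide reversibly.

**Step 5**
Reactants: 9 6-bromo-2-[(3-methylpenta-1,4-dien-3-yl)oxy]-3-(SEM-oxy)benzaldehyde
Product: 10 1-bromo-2-ethenyl-3-[(3-methylpenta-1,4-dien-3-yl)oxy]-4-(SEM-oxy)benzene (achiral triene)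
Conditions: Ph3PCH3Br, KOtBu, THF, 0 °C → rt
Reagents that add atoms: methyltriphenylphosphonium bromide (delivers CH2 as its ylide), C[P+](c1ccccc1)(c1ccccc1)c1ccccc1.[Br-]
Why: Wittig methylenation of the non-enolisable aryl aldehyde with the unstabilised ylide at or below room temperature, conditions that should leave the acetal, the aryl bromide and the bis-allylic ether untouched.

**Step 6**
Reactants: 10 1-bromo-2-ethenyl-3-[(3-methylpenta-1,4-dien-3-yl)oxy]-4-(SEM-oxy)benzene
Product: 11 (2R)-5-bromo-2-ethenyl-2-methyl-8-(SEM-oxy)-2H-chromene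
Conditions: Mo(N-2,6-i-Pr2C6H3)(CHCMe2Ph)(Biphen) (5 mol %, enantiomer chosen for the 2R product), C6H6 (0.05 M), 22 °C, N2, vessel vented for ethylene
Reagents that add atoms: none
Why: Ring-closing olefin metathesis through molybdacyclobutanes: the chiral alkylidene exchanges onto a terminal alkene of 10, and [2+2] cycloaddition with the partner alkene followed by cycloreversion joins the styrene CH carbon (C4) to the CH carbon of one C2 vinyl group (which becomes C3) and expels ethylene. The closest known reaction type is the catalytic enantioselective ring-closing metathesis that desymmetrises achiral trienes to cyclic tertiary ethers, together with the established metathesis closure of ortho-vinylaryl allyl ethers to 2H-chromenes. Ring B closes as a six-membered ring by head-to-head union of the two alkene CH carbons (C3=C4 formation; ring atoms O1, C2, C3, C4, C4a, C8a); closure between the two C2 vinyl groups is excluded because it would give a cyclopropene, and loss of ethylene to the nitrogen atmosphere drives the closure forward. C2 becomes stereogenic under catalyst control alone: in the two diastereomeric metallacyclobutane transition states either the methyl group or the spectator vinyl group at C2 is turned toward the arylimido and biphenolate walls, and the chiral diolate pocket should admit one enantiotopic vinyl group preferentially. The step needs enantiotopic-group selection and ring closure in preference to intermolecular metathesis; the first rests on the ligand, the second on dilution and on the quaternary carbinol carbon, which makes the vinyl group left in 11 a reluctant partner for further metathesis, while the ambient temperature keeps the bis-allylic aryl ether from sigmatropic rearrangement.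

**Step 7**
Reactants: 11 (2R)-5-bromo-2-ethenyl-2-methyl-8-(SEM-oxy)-2H-chromene
Product: 13 2-[(2R)-5-bromo-2-methyl-8-(SEM-oxy)-2H-chromen-2-yl]ethan-1-ol, via B-alkyl-9-BBN adduct 12 (not isolated)
Conditions: 9-BBN dimer, THF, 0 °C → rt; then 3 M NaOH, 30% H2O2, 0 °C
Reagents that add atoms: hydrogen peroxide, OO
Why: Hydroboration–oxidation, in which 9-BBN should add anti-Markovnikov to the monosubstituted vinyl group far faster than to the cis-disubstituted ring alkene C3=C4 and places boron 1,3 to O1 so that no β-alkoxy elimination is possible, after which alkaline peroxide replaces boron by hydroxyl without touching C2.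

**Step 8**
Reactants: 13 2-[(2R)-5-bromo-2-methyl-8-(SEM-oxy)-2H-chromen-2-yl]ethan-1-ol
Product: 15 ethyl (2E)-4-[(2R)-5-bromo-2-methyl-8-(SEM-oxy)-2H-chromen-2-yl]but-2-enoate, via chromen-2-ylacetaldehyde 14 (not isolated)
Conditions: DMP, NaHCO3, CH2Cl2, 0 °C → rt; then Ph3P=CHCO2Et, rt
Reagents that add atoms: ethyl (triphenylphosphoranylidene)acetate, CCOC(=O)C=P(c1ccccc1)(c1ccccc1)c1ccccc1
Why: Dess–Martin oxidation followed in the same flask by Wittig olefination with a stabilised ylide, which should give the (E)-enoate and keeps the β-aryloxy aldehyde away from base, so that retro-oxa-Michael opening of ring B (and with it loss of the C2 configuration) is avoided.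

**Step 9**
Reactants: 15 ethyl (2E)-4-[(2R)-5-bromo-2-methyl-8-(SEM-oxy)-2H-chromen-2-yl]but-2-enoate
Product: 17 (3E)-5-[(2R)-5-bromo-2-methyl-8-(SEM-oxy)-2H-chromen-2-yl]-2-methylpent-3-en-2-ol, via methyl enone 16 (not isolated)
Conditions: MeMgBr (3.5 equiv), THF, –40 → 0 °C; sat. aq NH4Cl
Reagents that add atoms: methylmagnesium bromide, C[Mg]Br
Why: Double Grignard addition to the ester by way of the methyl enone, both additions being 1,2 for the hard methyl nucleophile at low temperature, should give the tertiary allylic alcohol with the (E)-alkene and the aryl bromide unchanged.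

**Step 10**
Reactants: 18 2,4-dihydroxybenzaldehyde
Product: 19 2,4-bis(SEM-oxy)benzaldehyde
Conditions: NaH, SEMCl, DMF, 0 °C → rt
Reagents that add atoms: 2-(trimethylsilyl)ethoxymethyl chloride (SEMCl), C[Si](C)(C)CCOCCl
Why: Williamson-type O-alkylation of both sodium phenoxides (SEM protection), the hydrogen-bonded 2-hydroxyl being the reason for the stronger base.

**Step 11**
Reactants: 19 2,4-bis(SEM-oxy)benzaldehyde; 5 vinylmagnesium bromide
Product: 20 rac-1-[2,4-bis(SEM-oxy)phenyl]prop-2-en-1-ol
Conditions: THF, –78 → –20 °C; sat. aq NH4Cl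
Reagents that add atoms: none
Why: Grignard 1,2-addition of the vinyl nucleophile to the aryl aldehyde gives the allylic carbinol, used as the racemate because its stereocentre is erased in step 12.

**Step 12**
Reactants: 17 (3E)-5-[(2R)-5-bromo-2-methyl-8-(SEM-oxy)-2H-chromen-2-yl]-2-methylpent-3-en-2-ol; 20 rac-1-[2,4-bis(SEM-oxy)phenyl]prop-2-en-1-ol
Product: 22 1-[2,4-bis(SEM-oxy)phenyl]-3-{(2R)-2-[(2E)-4-hydroxy-4-methylpent-2-en-1-yl]-2-methyl-8-(SEM-oxy)-2H-chromen-5-yl}propan-1-one, via enol 21 (not isolated)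
Conditions: Pd(OAc)2 (5 mol %), P(t-Bu)3·HBF4 (6 mol %), Cy2NMe, 1,4-dioxane, 70 °C, dark
Reagents that add atoms: none
Why: Mizoroki–Heck arylation of a secondary allylic alcohol, in which oxidative addition of the C5–Br bond to zerovalent palladium and insertion at the terminal alkene carbon of 20 are followed by β-hydride elimination toward the carbinol C–H and tautomerisation of the enol, so that the saturated aryl ketone arises directly without a hydrogenation that would endanger C3=C4 or the side-chain alkene, and the monosubstituted alkene of 20 should react far faster than the two 1,2-disubstituted alkenes of 17.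

**Step 13**
Reactants: 22 1-[2,4-bis(SEM-oxy)phenyl]-3-{(2R)-2-[(2E)-4-hydroxy-4-methylpent-2-en-1-yl]-2-methyl-8-(SEM-oxy)-2H-chromen-5-yl}propan-1-one
Product: 23 1-(2,4-dihydroxyphenyl)-3-{(2R)-8-hydroxy-2-[(2E)-4-hydroxy-4-methylpent-2-en-1-yl]-2-methyl-2H-chromen-5-yl}propan-1-one
Conditions: TBAF, ethylenediamine, THF/DMPU, 60 °C, dark; then aq NH4Cl
Reagents that add atoms: none
Why: Fluoride-induced fragmentation of the three aryl SEM acetals (attack at silicon, loss of ethylene and formaldehyde, release of phenoxide, with ethylenediamine taking up the formaldehyde) is a non-acidic, non-reducing global deprotection that should leave the tertiary allylic alcohol, both alkenes and the C2 stereocentre untouched.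

**Compound list**

1 | 6-bromo-2-fluoro-3-methoxybenzaldehyde | COc1ccc(Br)c(C=O)c1F | starting material
2 | 6-bromo-2-fluoro-3-hydroxybenzaldehyde | O=Cc1c(Br)ccc(O)c1F | intermediate
3 | 6-bromo-2-fluoro-3-(SEM-oxy)benzaldehyde | O=Cc1c(Br)ccc(OCOCC[Si](C)(C)C)c1F | intermediate
4 | ethyl acetate | CCOC(C)=O | starting material
5 | vinylmagnesium bromide | C=C[Mg]Br | starting material
6 | but-3-en-2-one | CC(=O)C=C | intermediate
7 | 3-methylpenta-1,4-dien-3-ol | C=CC(C)(O)C=C | intermediate
8 | potassium 3-methylpenta-1,4-dien-3-olate | C=CC(C)([O-])C=C.[K+] | intermediate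
9 | 6-bromo-2-[(3-methylpenta-1,4-dien-3-yl)oxy]-3-(SEM-oxy)benzaldehyde | C=CC(C)(C=C)Oc1c(C=O)c(Br)ccc1OCOCC[Si](C)(C)C | intermediate
10 | 1-bromo-2-ethenyl-3-[(3-methylpenta-1,4-dien-3-yl)oxy]-4-(SEM-oxy)benzene (achiral) | C=CC(C)(C=C)Oc1c(C=C)c(Br)ccc1OCOCC[Si](C)(C)C | intermediate
11 | (2R)-5-bromo-2-ethenyl-2-methyl-8-(SEM-oxy)-2H-chromene | C=C[C@]1(C)C=Cc2c(Br)ccc(OCOCC[Si](C)(C)C)c2O1 | intermediate
12 | 9-{2-[(2R)-5-bromo-2-methyl-8-(SEM-oxy)-2H-chromen-2-yl]ethyl}-9-borabicyclo[3.3.1]nonane | C1CC2CCCC(C1)B2CC[C@]1(C)C=Cc2c(Br)ccc(OCOCC[Si](C)(C)C)c2O1 | intermediate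
13 | 2-[(2R)-5-bromo-2-methyl-8-(SEM-oxy)-2H-chromen-2-yl]ethan-1-ol | OCC[C@]1(C)C=Cc2c(Br)ccc(OCOCC[Si](C)(C)C)c2O1 | intermediate
14 | [(2R)-5-bromo-2-methyl-8-(SEM-oxy)-2H-chromen-2-yl]acetaldehyde | O=CC[C@]1(C)C=Cc2c(Br)ccc(OCOCC[Si](C)(C)C)c2O1 | intermediate
15 | ethyl (2E)-4-[(2R)-5-bromo-2-methyl-8-(SEM-oxy)-2H-chromen-2-yl]but-2-enoate | CCOC(=O)/C=C/C[C@]1(C)C=Cc2c(Br)ccc(OCOCC[Si](C)(C)C)c2O1 | intermediate
16 | (3E)-5-[(2R)-5-bromo-2-methyl-8-(SEM-oxy)-2H-chromen-2-yl]pent-3-en-2-one | CC(=O)/C=C/C[C@]1(C)C=Cc2c(Br)ccc(OCOCC[Si](C)(C)C)c2O1 | intermediate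
17 | (3E)-5-[(2R)-5-bromo-2-methyl-8-(SEM-oxy)-2H-chromen-2-yl]-2-methylpent-3-en-2-ol | CC(C)(O)/C=C/C[C@]1(C)C=Cc2c(Br)ccc(OCOCC[Si](C)(C)C)c2O1 | intermediate
18 | 2,4-dihydroxybenzaldehyde | O=Cc1ccc(O)cc1O | starting material
19 | 2,4-bis(SEM-oxy)benzaldehyde | O=Cc1ccc(OCOCC[Si](C)(C)C)cc1OCOCC[Si](C)(C)C | intermediate
20 | rac-1-[2,4-bis(SEM-oxy)phenyl]prop-2-en-1-ol | C=CC(O)c1ccc(OCOCC[Si](C)(C)C)cc1OCOCC[Si](C)(C)C | intermediate
21 | 1-[2,4-bis(SEM-oxy)phenyl]-3-{(2R)-2-[(2E)-4-hydroxy-4-methylpent-2-en-1-yl]-2-methyl-8-(SEM-oxy)-2H-chromen-5-yl}prop-1-en-1-ol (enol, alkene geometry undefined) | CC(C)(O)/C=C/C[C@]1(C)C=Cc2c(CC=C(O)c3ccc(OCOCC[Si](C)(C)C)cc3OCOCC[Si](C)(C)C)ccc(OCOCC[Si](C)(C)C)c2O1 | intermediate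
22 | 1-[2,4-bis(SEM-oxy)phenyl]-3-{(2R)-2-[(2E)-4-hydroxy-4-methylpent-2-en-1-yl]-2-methyl-8-(SEM-oxy)-2H-chromen-5-yl}propan-1-one | CC(C)(O)/C=C/C[C@]1(C)C=Cc2c(CCC(=O)c3ccc(OCOCC[Si](C)(C)C)cc3OCOCC[Si](C)(C)C)ccc(OCOCC[Si](C)(C)C)c2O1 | intermediate
23 | 1-(2,4-dihydroxyphenyl)-3-{(2R)-8-hydroxy-2-[(2E)-4-hydroxy-4-methylpent-2-en-1-yl]-2-methyl-2H-chromen-5-yl}propan-1-one | CC(C)(O)/C=C/C[C@]1(C)C=Cc2c(CCC(=O)c3ccc(O)cc3O)ccc(O)c2O1 | target

**Step count and risk**

Total step count: 13. Longest linear sequence: 10 steps (steps 1, 2, 4, 5, 6, 7, 8, 9, 12, 13).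

Steps most likely to fail:

1. Step 6. The catalyst may discriminate poorly between the two enantiotopic vinyl groups, may load first onto a carbinol vinyl group so that selection is less organised, or ethylene-mediated re-opening may erode enantiopurity. Fallback, from 10 back to 11: closure with RuCl2(H2IMes)(PCy3)(=CHPh) (second-generation Grubbs catalyst) in CH2Cl2 at 25–40 °C should give racemic 5-bromo-2-ethenyl-2-methyl-8-(SEM-oxy)-2H-chromene F1. Preparative chromatography on a chiral stationary phase (amylose tris(3,5-dimethylphenylcarbamate), supercritical CO2/i-PrOH) would then separate 11 from (2S)-5-bromo-2-ethenyl-2-methyl-8-(SEM-oxy)-2H-chromene F2, and the route continues from 11 at step 7.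

2. Step 4. Addition of the hindered tertiary alkoxide at the doubly flanked C–F carbon may be too slow, so that hydride transfer between aldehyde–alkoxide adducts or attack at the C–Br carbon takes over. Fallback, from 3 back to 9: oxidation of the aldehyde with I2 in aqueous NH3/THF should give 6-bromo-2-fluoro-3-(SEM-oxy)benzonitrile F3, whose smaller and stronger activating group cannot add alkoxide at carbon. Substitution of its fluoride by 8 (THF/DMF, 0 °C → rt) would give 6-bromo-2-[(3-methylpenta-1,4-dien-3-yl)oxy]-3-(SEM-oxy)benzonitrile F4. Reduction with DIBAL-H (toluene, –78 °C) leads to 1-{6-bromo-2-[(3-methylpenta-1,4-dien-3-yl)oxy]-3-(SEM-oxy)phenyl}methanimine F5, which buffered aqueous work-up (pH 5, 0 °C) hydrolyses to 9.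

3. Step 12. Oxidative addition at the electron-rich, ortho-substituted C–Br bond may be slow, β-hydride elimination may run toward the benzylic CH2 to give an allylic alcohol, or palladium hydride may move the side-chain alkene. Fallback, from 20 and 17 back to 22: hydroboration of 20 with 9-BBN (2.2 equiv, THF, 0 °C → rt) should give 9-{3-[2,4-bis(SEM-oxy)phenyl]-3-[(9-borabicyclo[3.3.1]nonan-9-yl)oxy]propyl}-9-borabicyclo[3.3.1]nonane F6. After residual B–H is quenched with aqueous K3PO4, B-alkyl Suzuki–Miyaura coupling with 17 (Pd(dppf)Cl2, aq K3PO4, THF/DMF, 50 °C) would give 1-[2,4-bis(SEM-oxy)phenyl]-3-{(2R)-2-[(2E)-4-hydroxy-4-methylpent-2-en-1-yl]-2-methyl-8-(SEM-oxy)-2H-chromen-5-yl}propan-1-ol F7 as a mixture of carbinol epimers. Oxidation of its benzylic secondary alcohol with DMP/NaHCO3 (CH2Cl2, 0 °C), to which the tertiary alcohol is inert, returns to 22.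

**Further compounds**

F1 | step 6 | racemic 5-bromo-2-ethenyl-2-methyl-8-(SEM-oxy)-2H-chromene | C=CC1(C)C=Cc2c(Br)ccc(OCOCC[Si](C)(C)C)c2O1
F2 | step 6 | (2S)-5-bromo-2-ethenyl-2-methyl-8-(SEM-oxy)-2H-chromene | C=C[C@@]1(C)C=Cc2c(Br)ccc(OCOCC[Si](C)(C)C)c2O1
F3 | step 4 | 6-bromo-2-fluoro-3-(SEM-oxy)benzonitrile | N#Cc1c(Br)ccc(OCOCC[Si](C)(C)C)c1F
F4 | step 4 | 6-bromo-2-[(3-methylpenta-1,4-dien-3-yl)oxy]-3-(SEM-oxy)benzonitrile | C=CC(C)(C=C)Oc1c(C#N)c(Br)ccc1OCOCC[Si](C)(C)C
F5 | step 4 | 1-{6-bromo-2-[(3-methylpenta-1,4-dien-3-yl)oxy]-3-(SEM-oxy)phenyl}methanimine | C=CC(C)(C=C)Oc1c(C=N)c(Br)ccc1OCOCC[Si](C)(C)C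
F6 | step 12 | 9-{3-[2,4-bis(SEM-oxy)phenyl]-3-[(9-borabicyclo[3.3.1]nonan-9-yl)oxy]propyl}-9-borabicyclo[3.3.1]nonane | C[Si](C)(C)CCOCOc1ccc(C(CCB2C3CCCC2CCC3)OB2C3CCCC2CCC3)c(OCOCC[Si](C)(C)C)c1
F7 | step 12 | 1-[2,4-bis(SEM-oxy)phenyl]-3-{(2R)-2-[(2E)-4-hydroxy-4-methylpent-2-en-1-yl]-2-methyl-8-(SEM-oxy)-2H-chromen-5-yl}propan-1-ol | CC(C)(O)/C=C/C[C@]1(C)C=Cc2c(CCC(O)c3ccc(OCOCC[Si](C)(C)C)cc3OCOCC[Si](C)(C)C)ccc(OCOCC[Si](C)(C)C)c2O1
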